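(The readings were computed on assumed constants, noise included.)

Every flask here begins with a leftover: at the start none of the solid monomer is in solution.

| setting | teal | amber | ochre | maple | birch | cedar | elm |
|---|---|---|---|---|---|---|---|
| solid monomer | 0.034 M | 0.075 M | 0.050 M | 0.050 M | 0.050 M | 0.050 M | 0.050 M |
| initiator | 1 mol% | 1 mol% | 2 mol% | 1 mol% | 1 mol% | 1 mol% | 1 mol% |
| temperature | 50 °C | 78 °C | 50 °C | 85 °C | 70 °C | 55 °C | 100 °C |
| remark | run made earlier | run made earlier | run made earlier |  |  |  |  |
| time |  |  |  | 15 h | 15 h | 15 h | 15 h |

| run | time / h | monomer in chains / % |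
|---|---|---|
| teal | 8.00 | 1.2 |
| teal | 15.0 | 1.1 |
| teal | 25.0 | 2.7 |
| teal | 30.0 | 3.7 |
| teal | 60.0 | 8.6 |
| teal | 120 | 19.2 |
| amber | 1.33 | 1.3 |
| amber | 2.50 | 0 |
| amber | 4.00 | 1.6 |
| amber | 6.00 | 1.9 |
| amber | 10.0 | 4.0 |
| amber | 20.0 | 12.3 |
| ochre | 8.00 | 0.8 |
| ochre | 15.0 | 0.8 |
| ochre | 30.0 | 4.5 |
| ochre | 60.0 | 12.3 |
| ochre | 120 | 27.3 |

(standard deviation of a reading: 0.5 percentage points)

- at the start none of the solid monomer is in solution
- a reading or a percentage of monomer in chains counts all its forms, free or not

* which flask leads in amount of monomer in chains, in percent of the solid monomer charged ("all alike" within 1.5 percentage points) (maple / birch / cedar / elm / all alike)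
* how much monomer in chains is there at the end, in percent of the solid monomer charged: maple
* how much monomer in chains is there at the end, in percent of the solid monomer charged: birch
* how much monomer in chains is there at the end, in percent of the solid monomer charged: cedar
* how much monomer in chains is there at the end, in percent of the solid monomer charged: elm

*Which concentration sets the rate?* I take it to be [free monomer], not the charge: chains grow from what has dissolved, and that starts at zero.

*What can you read from that?* A fill time: the moment at which the straight line through a run's last two readings, drawn back, reaches zero monomer in chains. The field calls it an induction period. Teal reads 11.3 h, ochre 10.8 h.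

*But ochre has twice the loading.* Yes, and its fill time reads about teal's, though its charge of 0.050 M differs from teal's 0.034 M as well, so I treat it, tentatively, as a matter of dissolving.

*And temperature?* Amber, at 78 °C, reads 5.18 h, shorter than teal. Its late slope, 0.00830 h⁻¹ as a fraction of the charge, is steeper than teal's 0.00177 h⁻¹.

*Amber differs from teal in charge too.* It does, and each slope rests on two readings. I carry that error.

*Then cedar?* Cedar lies between teal and amber in temperature. Interpolating straight gives cedar's fill time, 10.2 h. Interpolating the logarithm gives its slope, 0.00233 h⁻¹. Slope times time past the fill time makes 1.11% for cedar at 15 h.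

*The others?* Amber, hotter than teal, read the shorter fill and the steeper slope, though its charge differs too; elm is the hottest of the flasks asked about, so I rank it first. Maple and elm stand above the temperature of any run, and I give them no number; birch I leave unreckoned too.

The forecast, holding that the runs' lag “suggests slow dissolution rather than an inhibitor”, names elm and gives 8.5% for maple, 4.5% for birch, 13% for elm and 1.5% for cedar, above my figure.

The flasks give 13.9% for maple, 5.54% for birch, 1.53% for cedar and 20.0% for elm, so elm leads.

    initiator → 2 initiating radical (k = 0.0420 h⁻¹, Ea = 116 kJ mol⁻¹)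
    free monomer + initiating radical → growing radical + monomer in chains (k = 1.40 × 10⁵ M⁻¹ s⁻¹, Ea = 12.0 kJ mol⁻¹)
    free monomer + growing radical → monomer in chains + growing radical, rate k3*[growing radical]*[free monomer] (k = 1.50 × 10⁷ M⁻¹ h⁻¹, Ea = 38.0 kJ mol⁻¹)
    2 growing radical → dead chain (k = 4.00 × 10⁷ M⁻¹ s⁻¹, Ea = 19.0 kJ mol⁻¹)
    crystals ⇌ monomer in chains, rate k5*(cs5 - [monomer in chains]) while solid is left; crystals form when [monomer in chains] > cs5 (solubility = 26.0 mM, k = 2.50 h⁻¹)
    solid monomer ⇌ free monomer, rate k6*(cs6 - [free monomer]) while solid is left; crystals form when [free monomer] > cs6 (solubility = 46.0 mM, k = 0.0480 h⁻¹)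
    free monomer ⇌ dormant form (K = 12.0, k = 0.270 h⁻¹, Ea = 106 kJ mol⁻¹, ΔH = 6.00 kJ mol⁻¹)
    (constants at 100 °C)

Cedar's 1.53% stands 0.42 percentage points above my reckoning, where a reading scatters by 0.5 points. Now read cedar at 40 h instead, with the same slope and fill time: they give 6.94%, and that flask holds 7.61%. Its free monomer stands at 71.9% of the charge, against 45.3% at 15.0 h, and 15.7% of the charge is still solid monomer.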